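**Plan**

- Retrosynthesis (double primes mark the 4-hydroxyphenyl flavanone half): with the phenols unmasked last, the C2''–C3'' bond of ring C'' is cut first, then the inter-unit C3–C3'' bond, then the C2–aryl bond of ring C.
- Enabling feature: C2'' is a benzylic ether carbon between O1'' and C3'', and C3'' is alpha to the C4'' ketone, so a carbene at C3'' can insert into an O–CH2–aryl C–H bond of an aryl 4-(benzyloxy)benzyl ether on ring A'' and close pyranone ring C''.
- Forward: ring C is built first (chromone, then flavanone), the chain is joined at C3–C3'' by radical alkylation with a phenacyl bromide, a diazo group is placed on C3'', and ring C'' is closed last with Rh2(S-PTTL)4, dirhodium tetrakis[N-phthaloyl-(S)-tert-leucinate].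
- The aryl ketone ring is differentiated in three single operations: benzyl on the para oxygen, one 4-(benzyloxy)benzyl ether on an ortho oxygen (it delivers C2'' with its aryl group) and a triisopropylsilyl ether on the other ortho oxygen, which has no C–H bond placed for six-membered insertion.
- Stereochemistry: C2 from a rhodium-catalysed asymmetric conjugate addition; C3 trans by radical approach anti to the C2 aryl group and by thermodynamics; C2'' in the insertion (catalyst plus substrate); C3'' by base equilibration to trans.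

Key step: step 11

Assumption: the (S)-bisphosphine of step 3 and the S-configured dirhodium carboxylate of step 11 are taken to give the 2S and 2''R centres by analogy with simpler substrates; if a model run shows the opposite sense, the mirror-image ligand is used and nothing else changes.

**Route**

Step 1
Reactants: 1 2',4',6'-trihydroxyacetophenone
Product: 2 1-[2,4-bis(benzyloxy)-6-hydroxyphenyl]ethan-1-one
Conditions: BnBr (2.1 equiv), K2CO3, DMF, rt
Reagents that add atoms: benzyl bromide, BrCc1ccccc1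
Why: Williamson etherification; the hydroxyl hydrogen-bonded to the acetyl group is the least nucleophilic, so alkylation should stop at the 2,4-dibenzyl ether.

Step 2
Reactants: 2 1-[2,4-bis(benzyloxy)-6-hydroxyphenyl]ethan-1-one
Product: 4 5,7-bis(benzyloxy)-4H-chromen-4-one, via enaminone 3 (not isolated)
Conditions: Me2NCH(OMe)2, toluene, 100 °C; then conc. HCl, CH2Cl2, rt
Reagents that add atoms: N,N-dimethylformamide dimethyl acetal, COC(OC)N(C)C
Why: Enaminone route to chromones; condensation at the acetyl methyl group followed by acid-promoted addition of the phenol and loss of dimethylamine should give the 2,3-unsubstituted chromone.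

Step 3
Reactants: 4 5,7-bis(benzyloxy)-4H-chromen-4-one; 5 4-methoxyphenylboronic acid
Product: 6 (2S)-5,7-bis(benzyloxy)-2-(4-methoxyphenyl)chroman-4-one
Conditions: [Rh(OH)(cod)]2 (cat.), (S)-MeO-F12-BIPHEP, toluene/H2O, 40 °C
Reagents that add atoms: none
Why: Rhodium-catalysed asymmetric 1,4-addition of an arylboronic acid to a chromone (Hayashi–Miyaura reaction); the chiral bisphosphine selects the face of C2 and the base-free medium should prevent ring opening of the flavanone.

Step 4
Reactants: 6 (2S)-5,7-bis(benzyloxy)-2-(4-methoxyphenyl)chroman-4-one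
Product: 7 (2S)-5,7-bis(benzyloxy)-2-(4-methoxyphenyl)-4-(trimethylsilyloxy)-2H-chromene
Conditions: TMSOTf, Et3N, CH2Cl2, −20 to 0 °C; made directly before step 9 and used crude
Reagents that add atoms: trimethylsilyl trifluoromethanesulfonate, C[Si](C)(C)OS(=O)(=O)C(F)(F)F
Why: Soft enolisation to a silyl enol ether; no free enolate is formed, so E1cB opening of the pyranone and loss of the C2 configuration should be avoided.

Step 5
Reactants: 1 2',4',6'-trihydroxyacetophenone
Product: 8 1-[4-(benzyloxy)-2,6-dihydroxyphenyl]ethan-1-one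
Conditions: BnBr (1.0 equiv), K2CO3 (1.0 equiv), DMF, 0 °C to rt
Reagents that add atoms: benzyl bromide, BrCc1ccccc1
Why: Williamson etherification with one equivalent of halide; the para hydroxyl is the only one not hydrogen-bonded to the acetyl group and should react first, and any over-alkylated material is compound 2, which can be passed on to step 2.

Step 6
Reactants: 8 1-[4-(benzyloxy)-2,6-dihydroxyphenyl]ethan-1-one; 9 4-(benzyloxy)benzyl chloride
Product: 10 1-{4-(benzyloxy)-2-[4-(benzyloxy)benzyloxy]-6-hydroxyphenyl}ethan-1-one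
Conditions: 9 (1.0 equiv), K2CO3, KI (cat.), DMF, rt
Reagents that add atoms: none
Why: Williamson etherification; the two ortho hydroxyls of 8 are equivalent, and once one is alkylated the other is held in a strong hydrogen bond to the carbonyl, so the reaction should stop at the monoether as in step 1.

Step 7
Reactants: 10 1-{4-(benzyloxy)-2-[4-(benzyloxy)benzyloxy]-6-hydroxyphenyl}ethan-1-one
Product: 11 1-{4-(benzyloxy)-2-[4-(benzyloxy)benzyloxy]-6-[(triisopropylsilyl)oxy]phenyl}ethan-1-one
Conditions: NaH (1.05 equiv), THF, 0 °C; then iPr3SiCl, 0 °C to rt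
Reagents that add atoms: triisopropylsilyl chloride, CC(C)[Si](Cl)(C(C)C)C(C)C
Why: O-silylation of a sodium phenoxide; deprotonation breaks the chelate, one equivalent of hydride leaves the acetyl group untouched, and the bulky silyl ether gives an ortho oxygen without any C–H bond within reach of the later carbene.

Step 8
Reactants: 11 1-{4-(benzyloxy)-2-[4-(benzyloxy)benzyloxy]-6-[(triisopropylsilyl)oxy]phenyl}ethan-1-one
Product: 13 2-bromo-1-{4-(benzyloxy)-2-[4-(benzyloxy)benzyloxy]-6-[(triisopropylsilyl)oxy]phenyl}ethan-1-one, via silyl enol ether 12 (not isolated)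
Conditions: LiN(SiMe3)2, Me3SiCl (present from the start), THF, −78 °C; then NBS, −78 to 0 °C
Reagents that add atoms: N-bromosuccinimide, O=C1CCC(=O)N1Br
Why: Alpha-bromination of a ketone through its silyl enol ether; the enolate is trapped as it forms so the aryl silyl ether cannot migrate, the enol ether is far more nucleophilic at −78 °C than the alkoxyarene rings, and no HBr is generated that could cleave the 4-alkoxybenzyl ether.

Step 9
Reactants: 7 (2S)-5,7-bis(benzyloxy)-2-(4-methoxyphenyl)-4-(trimethylsilyloxy)-2H-chromene; 13 2-bromo-1-{4-(benzyloxy)-2-[4-(benzyloxy)benzyloxy]-6-[(triisopropylsilyl)oxy]phenyl}ethan-1-one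
Product: 14 (2S,3R)-5,7-bis(benzyloxy)-3-(2-{4-(benzyloxy)-2-[4-(benzyloxy)benzyloxy]-6-[(triisopropylsilyl)oxy]phenyl}-2-oxoethyl)-2-(4-methoxyphenyl)chroman-4-one
Conditions: fac-Ir(ppy)3 (1 mol %), 2,6-lutidine, MeCN/CH2Cl2, blue LEDs, rt; aq. NaHCO3 work-up
Reagents that add atoms: none
Why: Visible-light photoredox alkylation of a silyl enol ether with an alpha-bromo ketone (radical addition, then oxidation and desilylation); the electrophilic phenacyl radical should add to C3 anti to the C2 aryl group, giving the 2,3-trans 1,4-diketone, which is also the thermodynamic isomer.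

Step 10
Reactants: 14 (2S,3R)-5,7-bis(benzyloxy)-3-(2-{4-(benzyloxy)-2-[4-(benzyloxy)benzyloxy]-6-[(triisopropylsilyl)oxy]phenyl}-2-oxoethyl)-2-(4-methoxyphenyl)chroman-4-one
Product: 16 (2S,3R)-5,7-bis(benzyloxy)-3-(2-{4-(benzyloxy)-2-[4-(benzyloxy)benzyloxy]-6-[(triisopropylsilyl)oxy]phenyl}-1-diazo-2-oxoethyl)-2-(4-methoxyphenyl)chroman-4-one, via trifluoroacetyl diketone 15 (not isolated)
Conditions: LiN(SiMe3)2, THF, −78 °C, then CF3CO2CH2CF3; cold dilute aq. HCl; then MsN3, Et3N, H2O (1 equiv), MeCN, rt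
Reagents that add atoms: methanesulfonyl azide, CS(=O)(=O)N=[N+]=[N-]
Why: Detrifluoroacetylative diazo transfer (a deacylative Regitz reaction); the bulky amide should deprotonate the less hindered C3'' methylene and not the C3 methine, C-trifluoroacetylation activates that carbon alone, and azide transfer with loss of N-mesyltrifluoroacetamide leaves the diazo group at C3''.

Step 11
Reactants: 16 (2S,3R)-5,7-bis(benzyloxy)-3-(2-{4-(benzyloxy)-2-[4-(benzyloxy)benzyloxy]-6-[(triisopropylsilyl)oxy]phenyl}-1-diazo-2-oxoethyl)-2-(4-methoxyphenyl)chroman-4-one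
Product: 18 (2S,3R)-5,7-bis(benzyloxy)-3-{(2R,3S)-7-(benzyloxy)-2-[4-(benzyloxy)phenyl]-4-oxo-5-[(triisopropylsilyl)oxy]chroman-3-yl}-2-(4-methoxyphenyl)chroman-4-one, via cis insertion product 17 (not isolated)
Conditions: Rh2(S-PTTL)4 (2 mol %), CH2Cl2, −78 to −20 °C; then DBU (0.1 equiv), 0 °C
Reagents that add atoms: none
Why: Rh2(S-PTTL)4 expels N2 from the diazo ketone to give an electrophilic dirhodium carbene at C3'', which inserts through a concerted three-centre, hydride-transfer-like transition state into a C–H bond of the ortho ArO–CH2–aryl group and so forms C2''–C3''; the closest known reaction type is the dirhodium tetracarboxylate-catalysed intramolecular C–H insertion of ortho-alkoxyaryl alpha-diazo ketones to chroman-4-ones. Ring C'' closes by 1,6-insertion, the six-membered pyranone being the smallest ring available because the fifth atom from the carbene is the ether oxygen. C2'' is set by which of the two diastereotopic methylene hydrogens is replaced, a choice made by the chiral carboxylate ligands together with the resident C2 and C3 centres, and is expected to be R. C3'' should form cis to the new aryl group under kinetic control and is then moved by catalytic DBU to the 2'',3''-trans (3''S) arrangement, while C3 stays trans to its own aryl group. Site selectivity is secured by the substrate: the only C–H bonds within reach of a six-membered transition state are those of the 4-(benzyloxy)benzyl ether, activated by the ether oxygen and the electron-rich arene, whereas the nearest C–H bonds of the triisopropylsilyl ether would require a seven-membered ring and the para benzyl ether is out of reach. Insertion must also win over 1,2-hydride shift from C3–H and over oxonium-ylide formation with Stevens shift: C3–H lies alpha to the C4 ketone and is a poor hydride donor, the bulky phthalimido carboxylates at low temperature slow the shift, and the aryl ether oxygen is a weak nucleophile because it is conjugated with the C4'' carbonyl.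

Step 12
Reactants: 18 (2S,3R)-5,7-bis(benzyloxy)-3-{(2R,3S)-7-(benzyloxy)-2-[4-(benzyloxy)phenyl]-4-oxo-5-[(triisopropylsilyl)oxy]chroman-3-yl}-2-(4-methoxyphenyl)chroman-4-one
Product: 19 (2S,3R)-5,7-bis(benzyloxy)-3-{(2R,3S)-7-(benzyloxy)-2-[4-(benzyloxy)phenyl]-5-hydroxy-4-oxochroman-3-yl}-2-(4-methoxyphenyl)chroman-4-one
Conditions: Bu4NF, AcOH (1:1), THF, 0 °C
Reagents that add atoms: none
Why: Fluoride cleavage of an aryl silyl ether; the acetic acid buffer keeps the medium near neutral so that neither pyranone should open by retro-oxa-Michael reaction, and the freed 5''-hydroxyl is stabilised by its hydrogen bond to the C4'' carbonyl.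

Step 13
Reactants: 19 (2S,3R)-5,7-bis(benzyloxy)-3-{(2R,3S)-7-(benzyloxy)-2-[4-(benzyloxy)phenyl]-5-hydroxy-4-oxochroman-3-yl}-2-(4-methoxyphenyl)chroman-4-one
Product: 20 (2S,3R)-3-[(2R,3S)-5,7-dihydroxy-2-(4-hydroxyphenyl)-4-oxochroman-3-yl]-5,7-dihydroxy-2-(4-methoxyphenyl)chroman-4-one
Conditions: H2 (1 atm), 10% Pd/C, THF/MeOH, rt
Reagents that add atoms: none
Why: Catalytic hydrogenolysis of the four O-benzyl ethers; the two ring C2–O1 bonds, which are secondary and part of the pyranones, and the methyl ether should survive if the reaction is stopped once debenzylation is complete.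

**Compound list**

1 | 2',4',6'-trihydroxyacetophenone | CC(=O)c1c(O)cc(O)cc1O | starting material
2 | 1-[2,4-bis(benzyloxy)-6-hydroxyphenyl]ethan-1-one | CC(=O)c1c(O)cc(OCc2ccccc2)cc1OCc1ccccc1 | intermediate
3 | (E)-1-[2,4-bis(benzyloxy)-6-hydroxyphenyl]-3-(dimethylamino)prop-2-en-1-one | CN(C)/C=C/C(=O)c1c(O)cc(OCc2ccccc2)cc1OCc1ccccc1 | intermediate
4 | 5,7-bis(benzyloxy)-4H-chromen-4-one | O=c1ccoc2cc(OCc3ccccc3)cc(OCc3ccccc3)c12 | intermediate
5 | 4-methoxyphenylboronic acid | COc1ccc(B(O)O)cc1 | starting material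
6 | (2S)-5,7-bis(benzyloxy)-2-(4-methoxyphenyl)chroman-4-one | COc1ccc([C@H]2Oc3cc(OCc4ccccc4)cc(OCc4ccccc4)c3C(=O)C2)cc1 | intermediate
7 | (2S)-5,7-bis(benzyloxy)-2-(4-methoxyphenyl)-4-(trimethylsilyloxy)-2H-chromene | COc1ccc([C@H]2Oc3cc(OCc4ccccc4)cc(OCc4ccccc4)c3C(O[Si](C)(C)C)=C2)cc1 | intermediate
8 | 1-[4-(benzyloxy)-2,6-dihydroxyphenyl]ethan-1-one | CC(=O)c1c(O)cc(OCc2ccccc2)cc1O | intermediate
9 | 4-(benzyloxy)benzyl chloride | ClCc1ccc(OCc2ccccc2)cc1 | starting material
10 | 1-{4-(benzyloxy)-2-[4-(benzyloxy)benzyloxy]-6-hydroxyphenyl}ethan-1-one | CC(=O)c1c(O)cc(OCc2ccccc2)cc1OCc1ccc(OCc2ccccc2)cc1 | intermediate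
11 | 1-{4-(benzyloxy)-2-[4-(benzyloxy)benzyloxy]-6-[(triisopropylsilyl)oxy]phenyl}ethan-1-one | CC(=O)c1c(O[Si](C(C)C)(C(C)C)C(C)C)cc(OCc2ccccc2)cc1OCc1ccc(OCc2ccccc2)cc1 | intermediate
12 | {[1-{4-(benzyloxy)-2-[4-(benzyloxy)benzyloxy]-6-[(triisopropylsilyl)oxy]phenyl}vinyl]oxy}trimethylsilane | C=C(O[Si](C)(C)C)c1c(O[Si](C(C)C)(C(C)C)C(C)C)cc(OCc2ccccc2)cc1OCc1ccc(OCc2ccccc2)cc1 | intermediate
13 | 2-bromo-1-{4-(benzyloxy)-2-[4-(benzyloxy)benzyloxy]-6-[(triisopropylsilyl)oxy]phenyl}ethan-1-one | O=C(CBr)c1c(O[Si](C(C)C)(C(C)C)C(C)C)cc(OCc2ccccc2)cc1OCc1ccc(OCc2ccccc2)cc1 | intermediate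
14 | (2S,3R)-5,7-bis(benzyloxy)-3-(2-{4-(benzyloxy)-2-[4-(benzyloxy)benzyloxy]-6-[(triisopropylsilyl)oxy]phenyl}-2-oxoethyl)-2-(4-methoxyphenyl)chroman-4-one | COc1ccc([C@H]2Oc3cc(OCc4ccccc4)cc(OCc4ccccc4)c3C(=O)[C@@H]2CC(=O)c2c(O[Si](C(C)C)(C(C)C)C(C)C)cc(OCc3ccccc3)cc2OCc2ccc(OCc3ccccc3)cc2)cc1 | intermediate
15 | (2S,3R)-5,7-bis(benzyloxy)-3-(1-{4-(benzyloxy)-2-[4-(benzyloxy)benzyloxy]-6-[(triisopropylsilyl)oxy]benzoyl}-3,3,3-trifluoro-2-oxopropyl)-2-(4-methoxyphenyl)chroman-4-one (C3'' unassigned) | COc1ccc([C@H]2Oc3cc(OCc4ccccc4)cc(OCc4ccccc4)c3C(=O)[C@@H]2C(C(=O)C(F)(F)F)C(=O)c2c(O[Si](C(C)C)(C(C)C)C(C)C)cc(OCc3ccccc3)cc2OCc2ccc(OCc3ccccc3)cc2)cc1 | intermediate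
16 | (2S,3R)-5,7-bis(benzyloxy)-3-(2-{4-(benzyloxy)-2-[4-(benzyloxy)benzyloxy]-6-[(triisopropylsilyl)oxy]phenyl}-1-diazo-2-oxoethyl)-2-(4-methoxyphenyl)chroman-4-one | COc1ccc([C@H]2Oc3cc(OCc4ccccc4)cc(OCc4ccccc4)c3C(=O)[C@@H]2C(=[N+]=[N-])C(=O)c2c(O[Si](C(C)C)(C(C)C)C(C)C)cc(OCc3ccccc3)cc2OCc2ccc(OCc3ccccc3)cc2)cc1 | intermediate
17 | (2S,3R)-5,7-bis(benzyloxy)-3-{(2R,3R)-7-(benzyloxy)-2-[4-(benzyloxy)phenyl]-4-oxo-5-[(triisopropylsilyl)oxy]chroman-3-yl}-2-(4-methoxyphenyl)chroman-4-one (2'',3''-cis) | COc1ccc([C@H]2Oc3cc(OCc4ccccc4)cc(OCc4ccccc4)c3C(=O)[C@@H]2[C@H]2C(=O)c3c(O[Si](C(C)C)(C(C)C)C(C)C)cc(OCc4ccccc4)cc3O[C@H]2c2ccc(OCc3ccccc3)cc2)cc1 | intermediate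
18 | (2S,3R)-5,7-bis(benzyloxy)-3-{(2R,3S)-7-(benzyloxy)-2-[4-(benzyloxy)phenyl]-4-oxo-5-[(triisopropylsilyl)oxy]chroman-3-yl}-2-(4-methoxyphenyl)chroman-4-one | COc1ccc([C@H]2Oc3cc(OCc4ccccc4)cc(OCc4ccccc4)c3C(=O)[C@@H]2[C@@H]2C(=O)c3c(O[Si](C(C)C)(C(C)C)C(C)C)cc(OCc4ccccc4)cc3O[C@H]2c2ccc(OCc3ccccc3)cc2)cc1 | intermediate
19 | (2S,3R)-5,7-bis(benzyloxy)-3-{(2R,3S)-7-(benzyloxy)-2-[4-(benzyloxy)phenyl]-5-hydroxy-4-oxochroman-3-yl}-2-(4-methoxyphenyl)chroman-4-one | COc1ccc([C@H]2Oc3cc(OCc4ccccc4)cc(OCc4ccccc4)c3C(=O)[C@@H]2[C@@H]2C(=O)c3c(O)cc(OCc4ccccc4)cc3O[C@H]2c2ccc(OCc3ccccc3)cc2)cc1 | intermediate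
20 | (2S,3R)-3-[(2R,3S)-5,7-dihydroxy-2-(4-hydroxyphenyl)-4-oxochroman-3-yl]-5,7-dihydroxy-2-(4-methoxyphenyl)chroman-4-one | COc1ccc([C@H]2Oc3cc(O)cc(O)c3C(=O)[C@@H]2[C@@H]2C(=O)c3c(O)cc(O)cc3O[C@H]2c2ccc(O)cc2)cc1 | target

**Summary and risks**

Total step count: 13. Longest linear sequence: 9 steps (steps 1, 2, 3, 4, 9, 10, 11, 12, 13; the branch through steps 5, 6, 7, 8 is equally long).

Steps most likely to fail:

1. Step 11. The carbene may be diverted into 1,2-hydride shift from C3–H or into oxonium-ylide formation with Stevens shift of the benzylic group. It may also replace the wrong diastereotopic hydrogen if catalyst and substrate preferences oppose each other, and the DBU equilibration may open a pyranone by retro-oxa-Michael reaction. The fallback sets out from 14 and comes back at 18 without any carbene. MgBr2·OEt2 should remove, by chelation to the C4'' carbonyl, the ortho 4-(benzyloxy)benzyl ether of 14 and leave the silyl ether, giving the 2-hydroxyaryl ketone (2S,3R)-5,7-bis(benzyloxy)-3-(2-{4-(benzyloxy)-2-hydroxy-6-[(triisopropylsilyl)oxy]phenyl}-2-oxoethyl)-2-(4-methoxyphenyl)chroman-4-one F1. A Claisen–Schmidt condensation of this phenol with commercial 4-(benzyloxy)benzaldehyde (pyrrolidine, EtOH, warm) would give the alpha-substituted 2'-hydroxychalcone F2. Its oxa-Michael closure in the same flask forms ring C'' and leads to 18 together with the (2''S,3''R) diastereomer, which has to be separated because this closure is not catalyst-controlled.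

2. Step 10. Enolisation may occur at the C3 methine instead of the C3'' methylene, which would be followed by E1cB opening of ring C and erosion of the C2 configuration. The fallback sets out from 11 and 7 and comes back at 16, and places the activating acyl group before the two halves are joined. Crossed Claisen condensation of 11 with ethyl acetate (LiN(SiMe3)2, THF, −78 to 0 °C) should give 1-{4-(benzyloxy)-2-[4-(benzyloxy)benzyloxy]-6-[(triisopropylsilyl)oxy]phenyl}butane-1,3-dione F3. NBS would brominate its central carbon to give the 2-bromo-1,3-diketone F4. Photoredox coupling of this bromide with 7 under the conditions of step 9 should give the C3''-acetyl triketone F5. Its deacetylative Regitz diazo transfer (MsN3, DBU, MeCN, 0 °C) loses the unhindered acetyl group and gives 16 without any strong base meeting the flavanone.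

3. Step 9. The radical addition to the hindered C3 position may be slow, so that reduction of the bromide or hydrolysis of the silyl enol ether takes over. The fallback sets out from 7 and 12 and comes back at 14, and reverses the roles of the partners. NBS in THF at −78 °C should convert 7 into trans-configured (2R,3R)-5,7-bis(benzyloxy)-3-bromo-2-(4-methoxyphenyl)chroman-4-one F6. Under the same photoredox conditions the flavanon-3-yl radical from this bromide would add to the unhindered terminal carbon of silyl enol ether 12, here prepared from 11 as in step 8 and used crude without NBS, to give 14.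

Further compounds
F1 | step 11 | (2S,3R)-5,7-bis(benzyloxy)-3-(2-{4-(benzyloxy)-2-hydroxy-6-[(triisopropylsilyl)oxy]phenyl}-2-oxoethyl)-2-(4-methoxyphenyl)chroman-4-one | COc1ccc([C@H]2Oc3cc(OCc4ccccc4)cc(OCc4ccccc4)c3C(=O)[C@@H]2CC(=O)c2c(O[Si](C(C)C)(C(C)C)C(C)C)cc(OCc3ccccc3)cc2O)cc1
F2 | step 11 | (2S,3R)-5,7-bis(benzyloxy)-3-[(E)-1-[4-(benzyloxy)phenyl]-3-{4-(benzyloxy)-2-hydroxy-6-[(triisopropylsilyl)oxy]phenyl}-3-oxoprop-1-en-2-yl]-2-(4-methoxyphenyl)chroman-4-one | COc1ccc([C@H]2Oc3cc(OCc4ccccc4)cc(OCc4ccccc4)c3C(=O)[C@@H]2/C(=C\c2ccc(OCc3ccccc3)cc2)C(=O)c2c(O[Si](C(C)C)(C(C)C)C(C)C)cc(OCc3ccccc3)cc2O)cc1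
F3 | step 10 | 1-{4-(benzyloxy)-2-[4-(benzyloxy)benzyloxy]-6-[(triisopropylsilyl)oxy]phenyl}butane-1,3-dione | CC(=O)CC(=O)c1c(O[Si](C(C)C)(C(C)C)C(C)C)cc(OCc2ccccc2)cc1OCc1ccc(OCc2ccccc2)cc1
F4 | step 10 | 2-bromo-1-{4-(benzyloxy)-2-[4-(benzyloxy)benzyloxy]-6-[(triisopropylsilyl)oxy]phenyl}butane-1,3-dione | CC(=O)C(Br)C(=O)c1c(O[Si](C(C)C)(C(C)C)C(C)C)cc(OCc2ccccc2)cc1OCc1ccc(OCc2ccccc2)cc1
F5 | step 10 | (2S,3R)-3-(1-acetyl-2-{4-(benzyloxy)-2-[4-(benzyloxy)benzyloxy]-6-[(triisopropylsilyl)oxy]phenyl}-2-oxoethyl)-5,7-bis(benzyloxy)-2-(4-methoxyphenyl)chroman-4-one (C3'' unassigned) | COc1ccc([C@H]2Oc3cc(OCc4ccccc4)cc(OCc4ccccc4)c3C(=O)[C@@H]2C(C(C)=O)C(=O)c2c(O[Si](C(C)C)(C(C)C)C(C)C)cc(OCc3ccccc3)cc2OCc2ccc(OCc3ccccc3)cc2)cc1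
F6 | step 9 | (2R,3R)-5,7-bis(benzyloxy)-3-bromo-2-(4-methoxyphenyl)chroman-4-one | COc1ccc([C@H]2Oc3cc(OCc4ccccc4)cc(OCc4ccccc4)c3C(=O)[C@@H]2Br)cc1
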